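**Plan**
Numbering: O1–O2–C3(CH2CO2H)–C4(Et)–C5–C6(Et, chain); chain C7H2–C8H(Me)–C9H2–C10H(Et)–C11H=C12H–C13(=O)–C14H3.
Cuts: ester C–O; C11=C12 (Wittig); C3–CH2CO2Me and C6–Et (two peroxycarbenium alkylations); O1–O2 taken out of the ring with C3 and C6 rejoined as a C=C bond; C6–C7 (Negishi).
Enabling feature: the two O-bearing ring carbons C3 and C6 are 1,4-related through C4–C5. C3–C4–C5–C6 is therefore a four-membered carbocycle with O1–O2 inserted into one bond, and a 1-alkyl-3-ethylcyclobutene holds a single stereocentre (C4).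
Forward: 3-ethylcyclobutanone → scalemic cyclobutenyl triflate; chain iodide by Evans allylation and Zr-catalysed carboalumination; Negishi union; ozonolysis in MeOH expands the four-ring to the 1,2-dioxane; then C6–Et, C3–CH2CO2Me, enone, acid.
Stereochemistry: C4 from a chiral lithium amide. C6 and C3 come from axial attack on half-chair peroxycarbenium ions steered by C4, so the order of introduction tells Et from chain at C6. C10 from the oxazolidinone, C8 from the Zr catalyst, E-alkene from a stabilised ylide.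

Key step: step 10

Remarks: SC = (2S,4S)-5-[(tert-butyldiphenylsilyl)oxy]-4-ethyl-2-methylpentyl (C7–C11 of the target).
Assumption: lithium bis(1-phenylethyl)amide is taken to show asymmetric induction on 3-ethylcyclobutanone, as it does on 3-arylcyclobutanones. The enantiomer of the amine that gives the (3S)-enolate is used in step 3.
All peroxides are handled cold, in dilute solution and behind a shield.

**Step 1**
Reactants: 1 but-1-ene
Product: 2 (±)-2,2-dichloro-3-ethylcyclobutan-1-one
Conditions: Cl3CCOCl, Zn–Cu couple, Et2O–DME, 0 °C → rt (alkene condensed in)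
Reagents that add atoms: trichloroacetyl chloride, ClC(=O)C(Cl)(Cl)Cl
Why: Ketene–alkene [2+2] cycloaddition: dichloroketene made by zinc dechlorination bonds through its carbonyl carbon to the terminal CH2, which puts the ethyl group next to CCl2; the racemic centre ceases to be a stereocentre in step 2.

**Step 2**
Reactants: 2 (±)-2,2-dichloro-3-ethylcyclobutan-1-one
Product: 3 3-ethylcyclobutan-1-one
Conditions: Zn dust, AcOH, rt → 60 °C
Reagents that add atoms: none
Why: Reductive dechlorination of an α,α-dichloroketone through zinc enolates gives the achiral, mirror-symmetric ketone.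

**Step 3**
Reactants: 3 3-ethylcyclobutan-1-one
Product: 5 (3S)-3-ethylcyclobut-1-en-1-yl trifluoromethanesulfonate, via lithium enolate 4 (not isolated)
Conditions: C2-symmetric bis(1-phenylethyl)amine (the enantiomer that gives 5), n-BuLi, LiCl, THF, −100 °C; then N-(5-chloropyridin-2-yl)bis(trifluoromethanesulfonimide), −100 → −20 °C; aq. NH4Cl
Reagents that add atoms: N-(5-chloropyridin-2-yl)bis(trifluoromethanesulfonimide), O=S(=O)(N(c1ccc(Cl)cn1)S(=O)(=O)C(F)(F)F)C(F)(F)F
Why: Enantioselective deprotonation (chiral lithium amide desymmetrisation, LiCl keeping the selectivity under external quench) removes a proton from one of the two enantiotopic α-CH2 groups, and O-sulfonylation freezes enolate 4, so the ethyl-bearing carbon (future C4) becomes the (S)-stereocentre.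

**Step 4**
Reactants: 6 (4R)-4-benzyl-1,3-oxazolidin-2-one
Product: 7 (4R)-4-benzyl-3-butanoyl-1,3-oxazolidin-2-one
Conditions: butanoyl chloride, Et3N, DMAP (cat.), CH2Cl2, 0 °C → rt
Reagents that add atoms: butanoyl chloride, CCCC(=O)Cl
Why: DMAP-catalysed N-acylation of the oxazolidinone.

**Step 5**
Reactants: 7 (4R)-4-benzyl-3-butanoyl-1,3-oxazolidin-2-one
Product: 9 (4R)-4-benzyl-3-[(2S)-2-ethylpent-4-enoyl]-1,3-oxazolidin-2-one, via sodium Z-enolate 8 (not isolated)
Conditions: NaN(SiMe3)2, THF, −78 °C; allyl iodide, −78 → −40 °C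
Reagents that add atoms: allyl iodide, C=CCI
Why: Evans asymmetric alkylation: the chelated Z-enolate 8 is allylated on the face opposite the benzyl group, which sets the future C10 as (S).

**Step 6**
Reactants: 9 (4R)-4-benzyl-3-[(2S)-2-ethylpent-4-enoyl]-1,3-oxazolidin-2-one
Product: 10 (2S)-2-ethylpent-4-en-1-ol
Conditions: LiBH4, MeOH (1 equiv), Et2O, 0 °C
Reagents that add atoms: none
Why: Reductive cleavage of the N-acyl oxazolidinone by borohydride gives the primary alcohol without touching the alkene or the α-stereocentre.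

**Step 7**
Reactants: 10 (2S)-2-ethylpent-4-en-1-ol
Product: 11 tert-butyl{[(2S)-2-ethylpent-4-en-1-yl]oxy}diphenylsilane
Conditions: TBDPSCl, imidazole, CH2Cl2, rt
Reagents that add atoms: tert-butyl(chloro)diphenylsilane, CC(C)(C)[Si](Cl)(c1ccccc1)c1ccccc1
Why: Silyl ether formation; TBDPS is chosen because it withstands AlMe3, ozone, acid in methanol and the Lewis acids of steps 11 and 13.

**Step 8**
Reactants: 11 tert-butyl{[(2S)-2-ethylpent-4-en-1-yl]oxy}diphenylsilane
Product: 13 tert-butyl{[(2S,4S)-2-ethyl-5-iodo-4-methylpentyl]oxy}diphenylsilane, via alkyl(dimethyl)alane 12 (not isolated)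
Conditions: AlMe3, (+)-bis[(1-neomenthyl)indenyl]zirconium dichloride [(+)-(NMI)2ZrCl2, 5 mol %], methylaluminoxane (MeAlO)n (cat.), CH2Cl2, 0 °C → rt; then I2, THF, −30 °C → rt
Reagents that add atoms: trimethylaluminium, C[Al](C)C; iodine, II
Why: Zirconium-catalysed asymmetric carboalumination places methyl on the internal and aluminium on the terminal alkene carbon under catalyst control (the (+)-catalyst gives the (S)-2-methylalkyl series, setting C8), iodinolysis turns the C–Al bond into C–I, and any minor C8 epimer is removed by chromatography.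

**Step 9**
Reactants: 13 tert-butyl{[(2S,4S)-2-ethyl-5-iodo-4-methylpentyl]oxy}diphenylsilane; 5 (3S)-3-ethylcyclobut-1-en-1-yl trifluoromethanesulfonate
Product: 15 (3S)-3-ethyl-1-SC-cyclobut-1-ene, via alkylzinc iodide 14 (not isolated)
Conditions: 13, Zn dust (activated), LiCl, THF, 40 °C; then 5, Pd(dppf)Cl2 (5 mol %), THF, rt → 40 °C
Reagents that add atoms: none
Why: Negishi sp3–sp2 cross-coupling: zinc inserts into the primary C–I bond, zerovalent palladium adds to the alkenyl C–OTf bond, and the wide-bite dppf ligand favours reductive elimination over β-hydride loss; this forms C6–C7 and touches no stereocentre.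

**Step 10**
Reactants: 15 (3S)-3-ethyl-1-SC-cyclobut-1-ene
Product: 20 (4S)-4-ethyl-3,6-dimethoxy-6-SC-1,2-dioxane (mixture of C3/C6 anomers), via primary ozonide 16 (not isolated), via carbonyl oxide 17 (not isolated), via hydroperoxy ketal aldehyde 18 (not isolated), via methoxydioxanol 19 (not isolated)
Conditions: O3/O2, CH2Cl2–MeOH (4:1), −78 °C until 15 is consumed; Ar purge; then HC(OMe)3, camphorsulfonic acid (10 mol %), −78 → 0 °C
Reagents that add atoms: ozone, [O-][O+]=O; methanol, CO; trimethyl orthoformate, COC(OC)OC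
Why: Ozone adds to the strained, electron-rich trisubstituted C3=C6 bond in a 1,3-dipolar cycloaddition (16), and Criegee cycloreversion, driven by release of the four-ring strain, severs C3 from C6 to leave carbonyl oxide 17, whose two termini stay tied through C5–C4 and which methanol traps as hydroperoxy ketal 18. The hydroperoxide oxygen then adds to the C3 aldehyde in a 6-exo-trig closure (19), so the net event is insertion of O1–O2 into the carbocycle, four ring atoms becoming six, and acid with orthoformate caps the hemiacetal as 20. The closest known reaction type is ozonolysis of cycloalkenes in alcohols with closure of the α-alkoxy hydroperoxide onto the second carbonyl group, followed by acid-catalysed peroxyacetal exchange. The new centres C3 and C6 arise as uncontrolled anomeric mixtures on purpose, because both are erased through planar peroxycarbenium ions in steps 11 and 13, whereas C4 is not touched. The opposite sense of Criegee cleavage ends after exchange in the same 20, so regiochemistry and anomer ratio converge on one constitution. Chemoselectivity is secured because the ring C=C is the only ozone-reactive site at −78 °C, and C4 epimerisation is held back because the free aldehyde is captured intramolecularly in the cold.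

**Step 11**
Reactants: 20 (4S)-4-ethyl-3,6-dimethoxy-6-SC-1,2-dioxane
Product: 22 (4S,6R)-4-ethyl-6-ethynyl-3-methoxy-6-SC-1,2-dioxane (C3 anomers), via C6 peroxycarbenium ion 21 (not isolated)
Conditions: K[HC≡CBF3] (1.2 equiv), BF3·OEt2 (1.2 equiv), CH2Cl2–MeCN, −78 → −40 °C
Reagents that add atoms: potassium ethynyltrifluoroborate, C#C[B-](F)(F)F.[K+]
Why: Proposed new method: BF3 takes fluoride from the borate to give HC≡C–BF2, which ionises the more labile of the two C–OMe bonds, that of the ketal carbon C6 (tertiary, dialkyl-stabilised ion 21) rather than the acetal carbon C3; the resulting methoxy(ethynyl)difluoroborate hands its alkynyl group to C6, and the slim sp nucleophile enters along the axial, chair-forming trajectory of the half-chair with the C4 ethyl pseudo-equatorial, that is trans to that ethyl, which leaves the chain equatorial and sets C6 as (R). The closest known reaction types are the BF3-mediated axial C-alkynylation of cyclic acetals and glycosyl donors with alkynyltrifluoroborates and the Lewis acid-mediated allylation or enol silane alkylation of 3-alkoxy-1,2-dioxanes and -dioxolanes; only the pairing of a boron alkynyl donor with a peroxyketal is new.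

**Step 12**
Reactants: 22 (4S,6R)-4-ethyl-6-ethynyl-3-methoxy-6-SC-1,2-dioxane
Product: 24 (4S,6R)-4,6-diethyl-3-methoxy-6-SC-1,2-dioxane (C3 anomers), via vinyl dioxane 23 (not isolated)
Conditions: 2-nitrobenzenesulfonohydrazide (excess, in portions), Et3N, CH2Cl2, rt
Reagents that add atoms: none
Why: Diimide reduction transfers H2 in a concerted syn manner to C≡C and then to C=C (23) and, unlike catalytic hydrogenation, leaves the O–O bond intact.

**Step 13**
Reactants: 24 (4S,6R)-4,6-diethyl-3-methoxy-6-SC-1,2-dioxane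
Product: 26 methyl [(3S,4S,6R)-4,6-diethyl-6-SC-1,2-dioxan-3-yl]acetate, via C3 peroxycarbenium ion 25 (not isolated)
Conditions: tert-butyl[(1-methoxyvinyl)oxy]dimethylsilane (2 equiv), Me3SiOTf (0.2 equiv), CH2Cl2, −78 °C
Reagents that add atoms: tert-butyl[(1-methoxyvinyl)oxy]dimethylsilane, C=C(OC)O[Si](C)(C)C(C)(C)C
Why: Mukaiyama-type alkylation of a cyclic peroxyacetal, known for 3-alkoxy- and 3-acyloxy-1,2-dioxanes: Me3SiOTf ionises C3–OMe to ion 25, whose half-chair is locked because a ring flip would make the C4 ethyl and the C6 chain 1,3-diaxial, and the ketene acetal enters axially, cis to the pseudo-equatorial C4 ethyl and cis to the C6 chain, which sets C3 as (S).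

**Step 14**
Reactants: 26 methyl [(3S,4S,6R)-4,6-diethyl-6-SC-1,2-dioxan-3-yl]acetate
Product: 27 methyl {(3S,4S,6R)-4,6-diethyl-6-[(2S,4S)-4-ethyl-5-hydroxy-2-methylpentyl]-1,2-dioxan-3-yl}acetate
Conditions: HF·pyridine, pyridine, THF, 0 °C → rt
Reagents that add atoms: none
Why: Fluoride desilylation in a non-basic medium avoids Kornblum–DeLaMare cleavage at C3–H and retro-Michael loss of the β-peroxy ester.

**Step 15**
Reactants: 27 methyl {(3S,4S,6R)-4,6-diethyl-6-[(2S,4S)-4-ethyl-5-hydroxy-2-methylpentyl]-1,2-dioxan-3-yl}acetate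
Product: 28 methyl {(3S,4S,6R)-4,6-diethyl-6-[(2S,4S)-4-formyl-2-methylhexyl]-1,2-dioxan-3-yl}acetate
Conditions: DMP (1,1,1-triacetoxy-1,1-dihydro-1,2-benziodoxol-3(1H)-one), CH2Cl2, 0 °C → rt
Reagents that add atoms: none
Why: Hypervalent-iodine oxidation of the primary alcohol stops at the aldehyde under near-neutral conditions, which spare the peroxide and the α-stereocentre C10.

**Step 16**
Reactants: 28 methyl {(3S,4S,6R)-4,6-diethyl-6-[(2S,4S)-4-formyl-2-methylhexyl]-1,2-dioxan-3-yl}acetate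
Product: 29 methyl {(3S,4S,6R)-4,6-diethyl-6-[(2S,4S,5E)-4-ethyl-2-methyl-7-oxooct-5-en-1-yl]-1,2-dioxan-3-yl}acetate
Conditions: Ph3P=CHC(O)CH3, toluene, 50 °C
Reagents that add atoms: 1-(triphenyl-λ5-phosphanylidene)propan-2-one, CC(=O)C=P(c1ccccc1)(c1ccccc1)c1ccccc1
Why: Wittig olefination with a stabilised, essentially non-basic ylide gives the E-enone, does not epimerise C10 and does not reduce the dialkyl peroxide.

**Step 17**
Reactants: 29 methyl {(3S,4S,6R)-4,6-diethyl-6-[(2S,4S,5E)-4-ethyl-2-methyl-7-oxooct-5-en-1-yl]-1,2-dioxan-3-yl}acetate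
Product: 30 {(3S,4S,6R)-4,6-diethyl-6-[(2S,4S,5E)-4-ethyl-2-methyl-7-oxooct-5-en-1-yl]-1,2-dioxan-3-yl}acetic acid (target)
Conditions: LiOH, THF–H2O, 0 °C → rt; then 1 M HCl to pH 3
Reagents that add atoms: lithium hydroxide, [Li+].[OH-]
Why: Saponification of the unhindered methyl ester is fast at or below rt, and the carboxylate once formed no longer undergoes β-elimination of the peroxide.

**Compound list**
1 | but-1-ene | C=CCC | starting material
2 | (±)-2,2-dichloro-3-ethylcyclobutan-1-one | CCC1CC(=O)C1(Cl)Cl | intermediate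
3 | 3-ethylcyclobutan-1-one (achiral) | CCC1CC(=O)C1 | intermediate
4 | lithium (3S)-3-ethylcyclobut-1-en-1-olate | [Li]OC1=C[C@@H](CC)C1 | intermediate
5 | (3S)-3-ethylcyclobut-1-en-1-yl trifluoromethanesulfonate | O=S(=O)(OC1=C[C@@H](CC)C1)C(F)(F)F | intermediate
6 | (4R)-4-benzyl-1,3-oxazolidin-2-one | O=C1N[C@H](Cc2ccccc2)CO1 | starting material
7 | (4R)-4-benzyl-3-butanoyl-1,3-oxazolidin-2-one | CCCC(=O)N1[C@H](Cc2ccccc2)COC1=O | intermediate
8 | sodium (Z)-enolate of 7 | CC/C=C(\O[Na])N1[C@H](Cc2ccccc2)COC1=O | intermediate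
9 | (4R)-4-benzyl-3-[(2S)-2-ethylpent-4-enoyl]-1,3-oxazolidin-2-one | CC[C@H](C(=O)N1[C@H](Cc2ccccc2)COC1=O)CC=C | intermediate
10 | (2S)-2-ethylpent-4-en-1-ol | CC[C@H](CO)CC=C | intermediate
11 | tert-butyl{[(2S)-2-ethylpent-4-en-1-yl]oxy}diphenylsilane | CC[C@H](CO[Si](c3ccccc3)(c4ccccc4)C(C)(C)C)CC=C | intermediate
12 | {(2S,4S)-5-[(tert-butyldiphenylsilyl)oxy]-4-ethyl-2-methylpentyl}dimethylalane | CC[C@H](CO[Si](c3ccccc3)(c4ccccc4)C(C)(C)C)C[C@H](C)C[Al](C)C | intermediate
13 | tert-butyl{[(2S,4S)-2-ethyl-5-iodo-4-methylpentyl]oxy}diphenylsilane | CC[C@H](CO[Si](c3ccccc3)(c4ccccc4)C(C)(C)C)C[C@H](C)CI | intermediate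
14 | {(2S,4S)-5-[(tert-butyldiphenylsilyl)oxy]-4-ethyl-2-methylpentyl}zinc iodide | CC[C@H](CO[Si](c3ccccc3)(c4ccccc4)C(C)(C)C)C[C@H](C)C[Zn]I | intermediate
15 | (3S)-3-ethyl-1-SC-cyclobut-1-ene | CC[C@H](CO[Si](c3ccccc3)(c4ccccc4)C(C)(C)C)C[C@H](C)CC1=C[C@@H](CC)C1 | intermediate
16 | primary ozonide of 15, cis-fused 2,3,4-trioxabicyclo[3.2.0]heptane, O3 anti to the ethyl group | CC[C@H](CO[Si](c3ccccc3)(c4ccccc4)C(C)(C)C)C[C@H](C)C[C@]12C[C@H](CC)[C@H]1OOO2 | intermediate
17 | carbonyl oxide at C6 with aldehyde at C3, (4S) | CC[C@H](CO[Si](c3ccccc3)(c4ccccc4)C(C)(C)C)C[C@H](C)CC(=[O+][O-])C[C@H](CC)C=O | intermediate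
18 | (2S)-2-ethyl-4-hydroperoxy-4-methoxy-4-SC-butanal (C6 epimers) | CC[C@H](CO[Si](c3ccccc3)(c4ccccc4)C(C)(C)C)C[C@H](C)CC(OC)(OO)C[C@H](CC)C=O | intermediate
19 | (4S)-4-ethyl-6-methoxy-6-SC-1,2-dioxan-3-ol (C3/C6 anomers) | CC[C@H](CO[Si](c3ccccc3)(c4ccccc4)C(C)(C)C)C[C@H](C)CC1(OC)C[C@H](CC)C(O)OO1 | intermediate
20 | (4S)-4-ethyl-3,6-dimethoxy-6-SC-1,2-dioxane (C3/C6 anomers) | CC[C@H](CO[Si](c3ccccc3)(c4ccccc4)C(C)(C)C)C[C@H](C)CC1(OC)C[C@H](CC)C(OC)OO1 | intermediate
21 | C6 peroxycarbenium ion (O1=C6 cation, 3-methoxy, 4S) | CC[C@H](CO[Si](c3ccccc3)(c4ccccc4)C(C)(C)C)C[C@H](C)CC1=[O+]OC(OC)[C@@H](CC)C1 | intermediate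
22 | (4S,6R)-4-ethyl-6-ethynyl-3-methoxy-6-SC-1,2-dioxane (C3 anomers) | CC[C@H](CO[Si](c3ccccc3)(c4ccccc4)C(C)(C)C)C[C@H](C)C[C@]1(C#C)C[C@H](CC)C(OC)OO1 | intermediate
23 | (4S,6R)-6-ethenyl-4-ethyl-3-methoxy-6-SC-1,2-dioxane | CC[C@H](CO[Si](c3ccccc3)(c4ccccc4)C(C)(C)C)C[C@H](C)C[C@]1(C=C)C[C@H](CC)C(OC)OO1 | intermediate
24 | (4S,6R)-4,6-diethyl-3-methoxy-6-SC-1,2-dioxane (C3 anomers) | CC[C@H](CO[Si](c3ccccc3)(c4ccccc4)C(C)(C)C)C[C@H](C)C[C@]1(CC)C[C@H](CC)C(OC)OO1 | intermediate
25 | C3 peroxycarbenium ion (O2=C3 cation, 4S,6R) | CC[C@H](CO[Si](c3ccccc3)(c4ccccc4)C(C)(C)C)C[C@H](C)C[C@]1(CC)C[C@H](CC)C=[O+]O1 | intermediate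
26 | methyl [(3S,4S,6R)-4,6-diethyl-6-SC-1,2-dioxan-3-yl]acetate | CC[C@H](CO[Si](c3ccccc3)(c4ccccc4)C(C)(C)C)C[C@H](C)C[C@]1(CC)C[C@H](CC)[C@H](CC(=O)OC)OO1 | intermediate
27 | methyl {(3S,4S,6R)-4,6-diethyl-6-[(2S,4S)-4-ethyl-5-hydroxy-2-methylpentyl]-1,2-dioxan-3-yl}acetate | CC[C@H](CO)C[C@H](C)C[C@]1(CC)C[C@H](CC)[C@H](CC(=O)OC)OO1 | intermediate
28 | methyl {(3S,4S,6R)-4,6-diethyl-6-[(2S,4S)-4-formyl-2-methylhexyl]-1,2-dioxan-3-yl}acetate | CC[C@H](C=O)C[C@H](C)C[C@]1(CC)C[C@H](CC)[C@H](CC(=O)OC)OO1 | intermediate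
29 | methyl {(3S,4S,6R)-4,6-diethyl-6-[(2S,4S,5E)-4-ethyl-2-methyl-7-oxooct-5-en-1-yl]-1,2-dioxan-3-yl}acetate | CC[C@H](/C=C/C(C)=O)C[C@H](C)C[C@]1(CC)C[C@H](CC)[C@H](CC(=O)OC)OO1 | intermediate
30 | {(3S,4S,6R)-4,6-diethyl-6-[(2S,4S,5E)-4-ethyl-2-methyl-7-oxooct-5-en-1-yl]-1,2-dioxan-3-yl}acetic acid | CC[C@H](/C=C/C(C)=O)C[C@H](C)C[C@]1(CC)C[C@H](CC)[C@H](CC(=O)O)OO1 | target

**Count**
Total steps: 17. Longest linear sequence: 14 (steps 4–17).

**Steps most likely to fail**

1. Step 11.
Alkynyl transfer from boron may be slower than proton loss from the ion or O–O heterolysis. Ionisation may also start at C3. Transannular participation of the C3 methoxy group may erode the facial bias.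
Fallback, known chemistry only, from 20 back to 24:
- Peroxyketal 20 is alkylated with vinyloxytrimethylsilane and catalytic Me3SiOTf in CH2Cl2 at −78 °C. This is an enol silane alkylation of an alkoxydioxane with the same axial entry. It gives [(4S,6R)-4-ethyl-3-methoxy-6-SC-1,2-dioxan-6-yl]acetaldehyde F1.
- Condensation with 4-methylbenzenesulfonohydrazide gives the N-tosylhydrazone F2.
- Reduction with catecholborane, then NaOAc·3H2O (hydrazone reduction with diazene fragmentation), turns CH2CH=N into CH2CH3 and delivers 24.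

2. Step 10.
Intermolecular capture of the carbonyl oxide may give oligomeric peroxides. The acid treatment may open the ring to acyclic acetals. C4 may epimerise while the aldehyde is free.
Fallback from 15 back to 20:
- Dihydroxylation with OsO4 (cat.) and N-methylmorpholine N-oxide, anti to the ethyl group, gives cis-3-ethyl-1-SC-cyclobutane-1,2-diol F3.
- Glycol cleavage with NaIO4 gives the 1,4-keto aldehyde (2S)-2-ethyl-4-oxo-4-SC-butanal F4.
- Acid-catalysed double peroxyacetalisation with urea–hydrogen peroxide in MeOH/HC(OMe)3 closes 20.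

3. Step 13.
Facial selectivity may be poor because the axial approach runs next to the C4 ethyl group. The Lewis acid may also ionise the tertiary C6–O1 bond.
Fallback from 24 back to 26:
- Mild aqueous acid (AcOH–H2O–THF) hydrolyses 24 to the lactol (4S,6R)-4,6-diethyl-6-SC-1,2-dioxan-3-ol F5.
- The open hydroperoxy aldehyde form of F5 reacts with Ph3P=CHCO2Me to give the hydroperoxy enoate F6.
- Et2NH in CF3CH2OH closes the ring by intramolecular peroxy-Michael addition (6-exo-trig). The closure is reversible, so the unwanted C3 epimer can be separated and resubmitted until the material is funnelled into 26.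

**Further compounds**
F1 | step 11 | [(4S,6R)-4-ethyl-3-methoxy-6-SC-1,2-dioxan-6-yl]acetaldehyde | CC[C@H](CO[Si](c3ccccc3)(c4ccccc4)C(C)(C)C)C[C@H](C)C[C@]1(CC=O)C[C@H](CC)C(OC)OO1
F2 | step 11 | N-tosylhydrazone of F1 | CC[C@H](CO[Si](c3ccccc3)(c4ccccc4)C(C)(C)C)C[C@H](C)C[C@]1(CC=NNS(=O)(=O)c2ccc(C)cc2)C[C@H](CC)C(OC)OO1
F3 | step 10 | cis-3-ethyl-1-SC-cyclobutane-1,2-diol, both OH anti to ethyl | CC[C@H](CO[Si](c3ccccc3)(c4ccccc4)C(C)(C)C)C[C@H](C)C[C@]1(O)C[C@H](CC)[C@H]1O
F4 | step 10 | (2S)-2-ethyl-4-oxo-4-SC-butanal | CC[C@H](CO[Si](c3ccccc3)(c4ccccc4)C(C)(C)C)C[C@H](C)CC(=O)C[C@H](CC)C=O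
F5 | step 13 | (4S,6R)-4,6-diethyl-6-SC-1,2-dioxan-3-ol | CC[C@H](CO[Si](c3ccccc3)(c4ccccc4)C(C)(C)C)C[C@H](C)C[C@]1(CC)C[C@H](CC)C(O)OO1
F6 | step 13 | methyl (2E,4S,6R)-4,6-diethyl-6-hydroperoxy-6-SC-hex-2-enoate | CC[C@H](CO[Si](c3ccccc3)(c4ccccc4)C(C)(C)C)C[C@H](C)C[C@](OO)(CC)C[C@H](CC)/C=C/C(=O)OC
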